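Cuts: (a) the C6–C(=O) bond, leading back to a C6 aryllithium and a protected 4-hydroxybenzaldehyde; (b) the C3=C4 double bond of the pyran, by retro-metathesis; (c) the O1–C2 ether bond and the C8–CH2 prenyl bond, both traced to one reverse-prenyl carbonate, the second through an aromatic Claisen shift.
Enabling feature (chromene numbering O1, C2, C3, C4, C4a, C5–C8, C8a): the six-membered pyran contains one cis alkene, C3=C4, bonded to arene carbon C4a on one side and to the quaternary C2 on O1 on the other. Cutting it leaves a vinyl group on C4a and a CH2=CH–CMe2–O ether on the adjacent C8a, a 1,7-diene with two monosubstituted ends held ortho on ring A.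
Forward order: ring A is bought as 2,4,6-trihydroxybenzaldehyde, whose formyl carbon becomes C4. The C8 prenyl group, the O1–C2 ether and the C4a vinyl group follow in that order, metathesis closes the pyran, and ring B is joined at C6 last, before oxidation and global deprotection.
Stereochemistry: the target has no stereocentre. C3=C4 is cis because the six-membered ring allows nothing else, the prenyl alkene carries two identical methyl groups, and the transient carbinol centre from the aryl addition is erased by oxidation.

Key step: step 7

Assumption: MOMCl, Boc2O, methyltriphenylphosphonium bromide, IBX and both catalysts are taken as purchased reagents, and labels C2–C8a always refer to the chromene numbering of the target, also in open precursors.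

Step 1
Reactants: 1 2,4,6-trihydroxybenzaldehyde
Product: 2 2-hydroxy-4,6-bis(methoxymethoxy)benzaldehyde
Conditions: MOMCl (2.1 equiv), i-Pr2NEt (2.5 equiv), CH2Cl2, 0 °C to rt
Reagents that add atoms: chloromethyl methyl ether (MOMCl), COCCl
Why: Phenol O-alkylation (MOM protection): the para hydroxyl and one of the two equivalent ortho hydroxyls react, whereas the last one is locked in a hydrogen bond to the formyl oxygen and should stay free with two equivalents of reagent, which singles out the oxygen that later becomes O1.

Step 2
Reactants: 3 2-methylbut-3-en-2-ol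
Product: 5 tert-butyl 2-methylbut-3-en-2-yl carbonate, via lithium 2-methylbut-3-en-2-olate 4 (not isolated)
Conditions: n-BuLi (1.05 equiv), THF, 0 °C; Boc2O (1.1 equiv), 0 °C to rt; H2O
Reagents that add atoms: di-tert-butyl dicarbonate (Boc2O), CC(C)(C)OC(=O)OC(=O)OC(C)(C)C
Why: Alkoxide acylation: the lithium alkoxide of the tertiary allylic alcohol attacks a carbonyl group of Boc2O and expels tert-butyl carbonate, the standard entry to mixed tertiary allylic carbonates.

Step 3
Reactants: 2 2-hydroxy-4,6-bis(methoxymethoxy)benzaldehyde; 5 tert-butyl 2-methylbut-3-en-2-yl carbonate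
Product: 6 2,4-bis(methoxymethoxy)-6-(2-methylbut-3-en-2-yloxy)benzaldehyde
Conditions: 5 (1.5 equiv), Pd(PPh3)4 (5 mol %), THF, 0–5 °C
Reagents that add atoms: none
Why: Tsuji–Trost O-allylation: zerovalent palladium ionises the carbonate with loss of CO2, the released tert-butoxide deprotonates the phenol, and under kinetic control at low temperature the phenoxide attacks the more substituted, more cationic terminus of the 1,1-dimethyl-π-allyl complex to give the tertiary ether.

Step 4
Reactants: 6 2,4-bis(methoxymethoxy)-6-(2-methylbut-3-en-2-yloxy)benzaldehyde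
Product: 8 2-hydroxy-4,6-bis(methoxymethoxy)-3-(3-methylbut-2-enyl)benzaldehyde, via ortho-dienone 7 (not isolated)
Conditions: o-xylene, 130 °C
Reagents that add atoms: none
Why: Aromatic Claisen rearrangement: the [3,3] shift can end productively only at the one free ortho carbon (future C8), it inverts the allyl unit so that the 1,1-dimethylallyl ether arrives as a normal prenyl group, and tautomerisation of the dienone restores the chelated phenol.

Step 5
Reactants: 8 2-hydroxy-4,6-bis(methoxymethoxy)-3-(3-methylbut-2-enyl)benzaldehyde; 5 tert-butyl 2-methylbut-3-en-2-yl carbonate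
Product: 9 4,6-bis(methoxymethoxy)-2-(2-methylbut-3-en-2-yloxy)-3-(3-methylbut-2-enyl)benzaldehyde
Conditions: 5 (2 equiv), Pd(PPh3)4 (10 mol %), THF, 0–5 °C
Reagents that add atoms: none
Why: Tsuji–Trost O-allylation as in step 3: 8 offers a single free hydroxyl, so the tertiary ether can form only on the oxygen that becomes O1, and its salicylaldehyde-type acidity keeps it a competent partner for the π-allyl complex although it is flanked on both sides, a situation in which reverse prenylation of phenols is known.

Step 6
Reactants: 9 4,6-bis(methoxymethoxy)-2-(2-methylbut-3-en-2-yloxy)-3-(3-methylbut-2-enyl)benzaldehyde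
Product: 10 1-ethenyl-4,6-bis(methoxymethoxy)-2-(2-methylbut-3-en-2-yloxy)-3-(3-methylbut-2-enyl)benzene
Conditions: Ph3PCH3Br (1.5 equiv), KOtBu (1.4 equiv), THF, 0 °C to rt
Reagents that add atoms: methyltriphenylphosphonium bromide, C[P+](c1ccccc1)(c1ccccc1)c1ccccc1.[Br-]
Why: Wittig methylenation: the non-stabilised ylide adds to the only carbonyl group of 9, which has neither an enolisable position nor a base-labile group, and collapse of the oxaphosphetane gives the C4a vinyl group, a routine conversion for 2,6-dialkoxybenzaldehydes.

Step 7
Reactants: 10 1-ethenyl-4,6-bis(methoxymethoxy)-2-(2-methylbut-3-en-2-yloxy)-3-(3-methylbut-2-enyl)benzene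
Product: 11 5,7-bis(methoxymethoxy)-2,2-dimethyl-8-(3-methylbut-2-enyl)-2H-chromene
Conditions: second-generation Grubbs catalyst (H2IMes)(PCy3)Cl2Ru=CHPh (5 mol %), CH2Cl2 (5 mM), 40 °C, argon sparge
Reagents that add atoms: none
Why: Ring-closing olefin metathesis through ruthenacyclobutanes: the catalyst exchanges its benzylidene for the C4a vinyl group, the resulting o-alkoxybenzylidene adds [2+2] to the vinyl group on C2, and cycloreversion forms C3=C4 together with a ruthenium methylidene that picks up the next styrene and expels ethene. The closest known reaction type is the ring-closing metathesis of o-vinylaryl allyl ethers to 2H-chromenes, which includes ethers with a fully substituted carbon next to oxygen. One ring is closed, the six-membered pyran, by union of the two inner carbons of a 1,7-diene whose ends are fixed ortho on ring A and pushed together by the gem-dimethyl group at C2. No stereocentre is formed, and the new alkene can only be cis inside a six-membered ring. The step needs the two monosubstituted alkenes to react while the trisubstituted prenyl alkene at C8 stays untouched: ruthenium loads far more slowly on a trisubstituted alkene, the styrenyl carbene cannot reach the meta-placed prenyl group, and the only other closure (C2 vinyl onto the prenyl alkene, a seven-membered benzoxepine) would need the carbene on the neopentyl-like vinyl group, the slowest site to load. High dilution and the argon sparge remove ethene and so hold back dimerisation and ethenolysis of the prenyl group, and neutral conditions at 40 °C lie well below the threshold for [3,3] shift or ionisation of the tertiary aryl ether.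

Step 8
Reactants: 12 4-hydroxybenzaldehyde
Product: 13 4-(methoxymethoxy)benzaldehyde
Conditions: MOMCl (1.2 equiv), i-Pr2NEt (1.5 equiv), CH2Cl2, 0 °C to rt
Reagents that add atoms: chloromethyl methyl ether (MOMCl), COCCl
Why: Phenol O-alkylation (MOM protection): the acidic para-formyl phenol is the only nucleophilic site, and the acetal removes the proton that would quench the aryllithium of step 9.

Step 9
Reactants: 11 5,7-bis(methoxymethoxy)-2,2-dimethyl-8-(3-methylbut-2-enyl)-2H-chromene; 13 4-(methoxymethoxy)benzaldehyde
Product: 15 [5,7-bis(methoxymethoxy)-2,2-dimethyl-8-(3-methylbut-2-enyl)-2H-chromen-6-yl][4-(methoxymethoxy)phenyl]methanol (racemic), via chromen-6-yllithium 14 (not isolated)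
Conditions: n-BuLi (1.1 equiv), THF, −20 to 0 °C; 13 (1.2 equiv), −78 °C to rt; H2O
Reagents that add atoms: none
Why: Directed ortho-metalation followed by 1,2-addition: C6–H is the only aromatic hydrogen of ring A and lies between two MOM ethers that both coordinate lithium, so deprotonation there should outrun that of the allylic C8 methylene, and the aryllithium adds to the aldehyde without facial control to give a racemic carbinol whose stereocentre is removed in step 10.

Step 10
Reactants: 15 [5,7-bis(methoxymethoxy)-2,2-dimethyl-8-(3-methylbut-2-enyl)-2H-chromen-6-yl][4-(methoxymethoxy)phenyl]methanol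
Product: 16 [5,7-bis(methoxymethoxy)-2,2-dimethyl-8-(3-methylbut-2-enyl)-2H-chromen-6-yl][4-(methoxymethoxy)phenyl]methanone
Conditions: IBX (1.5 equiv), DMSO, rt
Reagents that add atoms: none
Why: IBX oxidation of a secondary, doubly benzylic alcohol: ligand exchange at iodine and collapse of the alkoxyperiodinane give the diaryl ketone and erase the carbinol stereocentre, while the prenyl alkene, the chromene and the MOM acetals are inert to this reagent at room temperature.

Step 11
Reactants: 16 [5,7-bis(methoxymethoxy)-2,2-dimethyl-8-(3-methylbut-2-enyl)-2H-chromen-6-yl][4-(methoxymethoxy)phenyl]methanone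
Product: 17 vismiaphenone E, [5,7-dihydroxy-2,2-dimethyl-8-(3-methylbut-2-enyl)-2H-chromen-6-yl](4-hydroxyphenyl)methanone
Conditions: HCl in MeOH (0.5 mol/L), rt
Reagents that add atoms: none
Why: Acid-catalysed acetal exchange (MOM cleavage): protonation of each O,O-acetal and capture of the oxocarbenium ion by methanol frees the three phenols, the two ethers next to the ketone being the fastest, and dilute acid at room temperature is a regime in which ortho-prenylphenols and 2,2-dimethylchromenes are known to persist.

Compound list
1 | 2,4,6-trihydroxybenzaldehyde | O=Cc1c(O)cc(O)cc1O | starting material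
2 | 2-hydroxy-4,6-bis(methoxymethoxy)benzaldehyde | O=Cc1c(O)cc(OCOC)cc1OCOC | intermediate
3 | 2-methylbut-3-en-2-ol | C=CC(C)(C)O | starting material
4 | lithium 2-methylbut-3-en-2-olate (not isolated) | C=CC(C)(C)[O-].[Li+] | intermediate
5 | tert-butyl 2-methylbut-3-en-2-yl carbonate | C=CC(C)(C)OC(=O)OC(C)(C)C | intermediate
6 | 2,4-bis(methoxymethoxy)-6-(2-methylbut-3-en-2-yloxy)benzaldehyde | O=Cc1c(OC(C)(C)C=C)cc(OCOC)cc1OCOC | intermediate
7 | 2,4-bis(methoxymethoxy)-5-(3-methylbut-2-enyl)-6-oxocyclohexa-1,3-diene-1-carbaldehyde (racemic, not isolated) | O=CC1=C(OCOC)C=C(OCOC)C(CC=C(C)C)C1=O | intermediate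
8 | 2-hydroxy-4,6-bis(methoxymethoxy)-3-(3-methylbut-2-enyl)benzaldehyde | O=Cc1c(O)c(CC=C(C)C)c(OCOC)cc1OCOC | intermediate
9 | 4,6-bis(methoxymethoxy)-2-(2-methylbut-3-en-2-yloxy)-3-(3-methylbut-2-enyl)benzaldehyde | O=Cc1c(OC(C)(C)C=C)c(CC=C(C)C)c(OCOC)cc1OCOC | intermediate
10 | 1-ethenyl-4,6-bis(methoxymethoxy)-2-(2-methylbut-3-en-2-yloxy)-3-(3-methylbut-2-enyl)benzene | C=Cc1c(OC(C)(C)C=C)c(CC=C(C)C)c(OCOC)cc1OCOC | intermediate
11 | 5,7-bis(methoxymethoxy)-2,2-dimethyl-8-(3-methylbut-2-enyl)-2H-chromene | CC(C)=CCc1c(OCOC)cc(OCOC)c2C=CC(C)(C)Oc12 | intermediate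
12 | 4-hydroxybenzaldehyde | O=Cc1ccc(O)cc1 | starting material
13 | 4-(methoxymethoxy)benzaldehyde | O=Cc1ccc(OCOC)cc1 | intermediate
14 | [5,7-bis(methoxymethoxy)-2,2-dimethyl-8-(3-methylbut-2-enyl)-2H-chromen-6-yl]lithium (not isolated) | [Li]c1c(OCOC)c(CC=C(C)C)c2OC(C)(C)C=Cc2c1OCOC | intermediate
15 | [5,7-bis(methoxymethoxy)-2,2-dimethyl-8-(3-methylbut-2-enyl)-2H-chromen-6-yl][4-(methoxymethoxy)phenyl]methanol (racemic) | OC(c1ccc(OCOC)cc1)c1c(OCOC)c(CC=C(C)C)c2OC(C)(C)C=Cc2c1OCOC | intermediate
16 | [5,7-bis(methoxymethoxy)-2,2-dimethyl-8-(3-methylbut-2-enyl)-2H-chromen-6-yl][4-(methoxymethoxy)phenyl]methanone | O=C(c1ccc(OCOC)cc1)c1c(OCOC)c(CC=C(C)C)c2OC(C)(C)C=Cc2c1OCOC | intermediate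
17 | vismiaphenone E | CC(C)=CCc1c(O)c(C(=O)c2ccc(O)cc2)c(O)c2c1OC(C)(C)C=C2 | target

Total step count: 11. Longest linear sequence: 9 (steps 1, 3, 4, 5, 6, 7, 9, 10, 11, from 2,4,6-trihydroxybenzaldehyde).

Steps most likely to fail

Step 5. The phenoxide is flanked by the formyl and prenyl groups, so its attack at the tertiary terminus of the π-allyl complex may be slow. Because it is also a good leaving group, zerovalent palladium may re-ionise the product and let the ether drift to the linear prenyl isomer. The fallback replaces the reversible π-allyl electrophile with an irreversible, sterically slim one. Starting from 8, copper-catalysed alkylation with 3-chloro-3-methylbut-1-yne (CuCl2·2H2O 1 mol %, DBU, MeCN, 0 °C) should give 4,6-bis(methoxymethoxy)-2-(2-methylbut-3-yn-2-yloxy)-3-(3-methylbut-2-enyl)benzaldehyde F1. In F1 both ortho positions are blocked, so no propargyl Claisen shift can occur. Semihydrogenation (H2, Pd/CaCO3 poisoned with Pb(OAc)2, quinoline, EtOAc), carried out before any vinyl group is present, rejoins the route at 9.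

Step 7. The vinyl group next to the quaternary C2 may engage too slowly. The catalyst could then decay, the styrene ends could couple between molecules, or the prenyl alkene could be scrambled by cross-metathesis. The fallback builds the same pyran by a pericyclic closure. Starting from 8, addition of 2-methylprop-1-enylmagnesium bromide (2.5 equiv, THF, 0 °C) should give 2-(1-hydroxy-3-methylbut-2-enyl)-3,5-bis(methoxymethoxy)-6-(3-methylbut-2-enyl)phenol F2. Warming F2 in toluene (80–110 °C) expels water to form the o-quinone methide (6Z)-3,5-bis(methoxymethoxy)-6-(3-methylbut-2-enylidene)-2-(3-methylbut-2-enyl)cyclohexa-2,4-dien-1-one F3. Oxa-6π electrocyclisation of F3 forms O1–C2 and rejoins the route at 11.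

Step 11. The ring B acetal has no neighbouring carbonyl group and is cleaved more slowly than the other two. During the longer acid contact the freed C7 hydroxyl may add to the protonated prenyl alkene, or methanol may add across C3=C4. The fallback removes the slow acetal from the plan by using an orthogonal silyl group.
- Starting from 11, lithiation as in step 9 (14) and addition to commercial 4-(tert-butyldimethylsilyloxy)benzaldehyde should give the racemic silyl-protected carbinol F4.
- IBX in DMSO should convert F4 into the silyl-protected benzophenone F5.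
- Brief contact with catalytic p-TsOH·H2O in MeOH at rt should cleave only the two carbonyl-activated MOM ethers and give the 5,7-dihydroxy silyl ether F6.
- TBAF buffered with AcOH (THF, 0 °C) then removes the aryl silyl ether without acid and arrives at 17.

Further compounds
F1 | step 5 | 4,6-bis(methoxymethoxy)-2-(2-methylbut-3-yn-2-yloxy)-3-(3-methylbut-2-enyl)benzaldehyde | O=Cc1c(OC(C)(C)C#C)c(CC=C(C)C)c(OCOC)cc1OCOC
F2 | step 7 | 2-(1-hydroxy-3-methylbut-2-enyl)-3,5-bis(methoxymethoxy)-6-(3-methylbut-2-enyl)phenol (racemic) | CC(C)=CC(O)c1c(O)c(CC=C(C)C)c(OCOC)cc1OCOC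
F3 | step 7 | (6Z)-3,5-bis(methoxymethoxy)-6-(3-methylbut-2-enylidene)-2-(3-methylbut-2-enyl)cyclohexa-2,4-dien-1-one | CC(C)=C/C=C1\C(=O)C(CC=C(C)C)=C(OCOC)C=C1OCOC
F4 | step 11 | [5,7-bis(methoxymethoxy)-2,2-dimethyl-8-(3-methylbut-2-enyl)-2H-chromen-6-yl][4-(tert-butyldimethylsilyloxy)phenyl]methanol (racemic) | OC(c1ccc(O[Si](C)(C)C(C)(C)C)cc1)c1c(OCOC)c(CC=C(C)C)c2OC(C)(C)C=Cc2c1OCOC
F5 | step 11 | [5,7-bis(methoxymethoxy)-2,2-dimethyl-8-(3-methylbut-2-enyl)-2H-chromen-6-yl][4-(tert-butyldimethylsilyloxy)phenyl]methanone | O=C(c1ccc(O[Si](C)(C)C(C)(C)C)cc1)c1c(OCOC)c(CC=C(C)C)c2OC(C)(C)C=Cc2c1OCOC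
F6 | step 11 | [5,7-dihydroxy-2,2-dimethyl-8-(3-methylbut-2-enyl)-2H-chromen-6-yl][4-(tert-butyldimethylsilyloxy)phenyl]methanone | O=C(c1ccc(O[Si](C)(C)C(C)(C)C)cc1)c1c(O)c(CC=C(C)C)c2OC(C)(C)C=Cc2c1O
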